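**Retrosynthetic overview**
1. Feature: in the dihydroisocoumarin, the run C6–C5–C4a–C4–C3–O2 has the connectivity of a 6-alkyl-5,6-dihydropyran-2-one (C6 = lactone carbonyl carbon, O2 = ring oxygen, C3 = carbinol stereocentre). The run C7–C8–C8a–C1 is the carbon chain of methyl acetoacetate, so resorcinol ring A is a cyclohexane-1,3-dione one dehydrogenation short of aromatic.
2. End game (retro): re-protect the primary alcohol, remove the methyl group from the C6 oxygen, and add two hydrogens back to ring A to reach the 1,6,8-trione.
3. Key disconnection: cut C4a–C8a (Michael), C6–C7 (Claisen) and O2–C1 (lactonisation) of the trione, which gives the (R)-dihydropyranone and methyl acetoacetate.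
4. The dihydropyranone goes back by ring-closing metathesis to the acrylate of an (R)-homoallylic alcohol. That alcohol goes back by two copper-catalysed Grignard openings to (R)-epichlorohydrin, vinylmagnesium bromide and silyl-protected 10-bromodecan-1-ol, so C3 is bought and its C–O bond is never broken.
5. Order of ring formation: sacrificial pyranone ring (metathesis), then carbocycle A and lactone ring B in one flask (the pyranone ring opens as A closes), with ring A aromatised afterwards.

Key step: step 7

Assumption: the annulation product and the species leading to it are drawn as neutral keto tautomers, although they should be sodium enolates in the flask and the product should be largely enolised after work-up; C4a and C8a are left undefined because both centres are erased on aromatisation.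

Step 1
Reactants: 1 10-bromodecan-1-ol
Product: 2 tert-butyl[(10-bromodecyl)oxy]dimethylsilane
Conditions: TBSCl (1.1 equiv), imidazole (1.5 equiv), CH2Cl2, 0 °C → rt
Reagents that add atoms: tert-butyldimethylsilyl chloride (TBSCl), CC(C)(C)[Si](C)(C)Cl
Why: Imidazole-promoted O-silylation masks the hydroxyl so that the bromide can be converted into a Grignard reagent in the next step.

Step 2
Reactants: 2 tert-butyl[(10-bromodecyl)oxy]dimethylsilane; 3 (R)-epichlorohydrin
Product: 5 (2R)-13-(tert-butyldimethylsilyloxy)-1-chlorotridecan-2-ol, via 10-(tert-butyldimethylsilyloxy)decylmagnesium bromide 4 (not isolated)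
Conditions: Mg turnings, THF, 45 °C; then CuI (10 mol %), 3, THF, −40 → −10 °C; sat. aq. NH4Cl
Reagents that add atoms: none
Why: Copper-catalysed Grignard opening of an epoxide occurs in SN2 fashion at the unhindered ring CH2 of 3, faster than attack at C–Cl, so the C–O bond of the stereocentre is untouched and the (R) carbinol that becomes C3 comes straight from the chiral pool.

Step 3
Reactants: 5 (2R)-13-(tert-butyldimethylsilyloxy)-1-chlorotridecan-2-ol
Product: 6 (2R)-2-[11-(tert-butyldimethylsilyloxy)undecyl]oxirane
Conditions: powdered NaOH (3 equiv), Et2O, rt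
Reagents that add atoms: none
Why: Intramolecular Williamson (halohydrin) closure displaces the primary chloride with the alkoxide, so the carbinol carbon keeps its configuration and the silyl ether tolerates the base.

Step 4
Reactants: 6 (2R)-2-[11-(tert-butyldimethylsilyloxy)undecyl]oxirane; 7 vinylmagnesium bromide (1 M in THF)
Product: 8 (4R)-15-(tert-butyldimethylsilyloxy)pentadec-1-en-4-ol
Conditions: CuI (15 mol %), THF, −30 → 0 °C; sat. aq. NH4Cl
Reagents that add atoms: none
Why: Copper-catalysed vinyl Grignard opening of a terminal epoxide is regioselective for the CH2 terminus and does not touch the stereocentre, giving the (R) homoallylic alcohol.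

Step 5
Reactants: 8 (4R)-15-(tert-butyldimethylsilyloxy)pentadec-1-en-4-ol; 9 acryloyl chloride
Product: 10 (4R)-15-(tert-butyldimethylsilyloxy)pentadec-1-en-4-yl prop-2-enoate
Conditions: Et3N (2.5 equiv), DMAP (5 mol %), CH2Cl2, 0 °C → rt
Reagents that add atoms: none
Why: DMAP-catalysed O-acylation with an acid chloride reacts at the O–H bond only, so the second alkene is installed with no change at carbon.

Step 6
Reactants: 10 (4R)-15-(tert-butyldimethylsilyloxy)pentadec-1-en-4-yl prop-2-enoate
Product: 11 (6R)-6-[11-(tert-butyldimethylsilyloxy)undecyl]-5,6-dihydro-2H-pyran-2-one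
Conditions: second-generation Grubbs catalyst RuCl2(=CHPh)(PCy3)(H2IMes) (3 mol %), CH2Cl2 (0.01 M), 40 °C
Reagents that add atoms: none
Why: Ring-closing metathesis of homoallyl acrylates to 5,6-dihydropyran-2-ones is a standard use of this carbene–ruthenium catalyst, driven by loss of ethene and necessarily giving the Z ring alkene.

Step 7
Reactants: 11 (6R)-6-[11-(tert-butyldimethylsilyloxy)undecyl]-5,6-dihydro-2H-pyran-2-one; 12 methyl acetoacetate
Product: 16 (3R)-3-[11-(tert-butyldimethylsilyloxy)undecyl]-3,4,4a,5,7,8a-hexahydroisochromene-1,6,8-trione, via sodium enolate of methyl acetoacetate 13 (not isolated), via Michael adduct 14 (not isolated), via ring-A hydroxy ester 15 (not isolated)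
Conditions: 12 (1.3 equiv), NaOMe (1.1 equiv), MeOH, 0 °C; add 11, 0 °C → rt until 11 is consumed; then 65 °C; cold 1 M HCl to pH 3–4; crude in toluene, 110 °C
Reagents that add atoms: none
Why: Proposed new method: enolate 13 adds through its central carbon to pyranone C4 (bond C4a–C8a) to give 14; proton exchange in methanol makes the methyl-ketone enolate available, whose carbon (C7) attacks the lactone carbonyl (bond C6–C7) and releases the C3 oxygen in 15, which then displaces methoxide from the adjacent ester (bond O2–C1), and deprotonation of the strongly acidic 1,3-dione pulls every equilibrium towards 16. The closest known reaction type is the NaOMe-mediated Michael–Claisen (3+3) condensation of acetoacetates with crotonates to dihydroresorcylates; new here is the cyclic acceptor, whose ring oxygen is passed on to the acetoacetate ester. Ring A closes 6-(enolendo)-exo-trig, either across the lactone through a 2-oxabicyclo[3.3.1]nonane tetrahedral intermediate or, after methanolysis of the saturated lactone, on the open methyl ester exactly as in the classical case, and ring B closes 6-exo-trig. C4a is set by attack anti to the pyranone C6 chain (which leaves the new arm axial and so within reach of the carbonyl) and C8a equilibrates by enolisation, but neither matters because both become sp2 in step 8, whereas C3 is safe because only acyl–oxygen bonds are broken and made at O2. The step needs 1,4-addition to outrun removal of pyranone C5–H with eliminative ring opening to a dienoate and attack of methoxide at the carbonyl: the planar cyclic Z-enoate is a better acceptor than a crotonate, 13 is too weak a base for the γ-proton, 12 is kept in excess over NaOMe so that little free methoxide is present, and heat is applied only once 11 is consumed. Because the acidic dione can protonate the released alkoxide before it lactonises, any 15 left after acidification is converged on 16 by heating in toluene, the known thermal transesterification of β-keto esters.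

Step 8
Reactants: 16 (3R)-3-[11-(tert-butyldimethylsilyloxy)undecyl]-3,4,4a,5,7,8a-hexahydroisochromene-1,6,8-trione
Product: 17 (3R)-3-[11-(tert-butyldimethylsilyloxy)undecyl]-6,8-dihydroxy-3,4-dihydroisochromen-1-one
Conditions: DDQ (1.2 equiv), anhydrous 1,4-dioxane, 90 °C
Reagents that add atoms: none
Why: Quinone dehydrogenation of an enolised cyclohexane-1,3-dione, a known way from dihydroresorcylates to resorcylates, should proceed by hydride transfer from the C4a/C5 region to DDQ, proton loss and tautomerisation of the dienone to the arene, which erases C4a and C8a, leaves the remote C3 alone and, being run dry, spares the silyl ether.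

Step 9
Reactants: 17 (3R)-3-[11-(tert-butyldimethylsilyloxy)undecyl]-6,8-dihydroxy-3,4-dihydroisochromen-1-one
Product: 18 (3R)-3-[11-(tert-butyldimethylsilyloxy)undecyl]-8-hydroxy-6-methoxy-3,4-dihydroisochromen-1-one
Conditions: MeI (1.05 equiv), K2CO3 (1.1 equiv), acetone, rt
Reagents that add atoms: iodomethane (MeI), CI
Why: Williamson ether synthesis under weak base is selective for the C6 hydroxyl, because the C8 hydroxyl is hydrogen-bonded to the C1 carbonyl and is both less acidic and less nucleophilic, as is well established for 2,4-dihydroxybenzoates.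

Step 10
Reactants: 18 (3R)-3-[11-(tert-butyldimethylsilyloxy)undecyl]-8-hydroxy-6-methoxy-3,4-dihydroisochromen-1-one
Product: 19 (3R)-8-hydroxy-3-(11-hydroxyundecyl)-6-methoxy-3,4-dihydroisochromen-1-one
Conditions: HF·pyridine, THF, 0 °C → rt
Reagents that add atoms: none
Why: Fluoride-driven desilylation, paid for by the strong Si–F bond and run under mildly acidic conditions, frees the primary alcohol without affecting lactone, phenol, aryl ether or C3.

**Compound list**
1 | 10-bromodecan-1-ol | OCCCCCCCCCCBr | starting material
2 | tert-butyl[(10-bromodecyl)oxy]dimethylsilane | BrCCCCCCCCCCO[Si](C)(C)C(C)(C)C | intermediate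
3 | (R)-epichlorohydrin, (2R)-2-(chloromethyl)oxirane | ClC[C@H]1CO1 | starting material
4 | 10-(tert-butyldimethylsilyloxy)decylmagnesium bromide (not isolated) | Br[Mg]CCCCCCCCCCO[Si](C)(C)C(C)(C)C | intermediate
5 | (2R)-13-(tert-butyldimethylsilyloxy)-1-chlorotridecan-2-ol | ClC[C@H](O)CCCCCCCCCCCO[Si](C)(C)C(C)(C)C | intermediate
6 | (2R)-2-[11-(tert-butyldimethylsilyloxy)undecyl]oxirane | C1[C@H](O1)CCCCCCCCCCCO[Si](C)(C)C(C)(C)C | intermediate
7 | vinylmagnesium bromide | C=C[Mg]Br | starting material
8 | (4R)-15-(tert-butyldimethylsilyloxy)pentadec-1-en-4-ol | C=CC[C@H](O)CCCCCCCCCCCO[Si](C)(C)C(C)(C)C | intermediate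
9 | acryloyl chloride | C=CC(=O)Cl | starting material
10 | (4R)-15-(tert-butyldimethylsilyloxy)pentadec-1-en-4-yl prop-2-enoate | C=CC[C@H](OC(=O)C=C)CCCCCCCCCCCO[Si](C)(C)C(C)(C)C | intermediate
11 | (6R)-6-[11-(tert-butyldimethylsilyloxy)undecyl]-5,6-dihydro-2H-pyran-2-one | O=C1C=CC[C@@H](CCCCCCCCCCCO[Si](C)(C)C(C)(C)C)O1 | intermediate
12 | methyl acetoacetate | CC(=O)CC(=O)OC | starting material
13 | sodium enolate of methyl acetoacetate (not isolated) | [Na+].COC(=O)C=C(C)[O-] | intermediate
14 | methyl 2-{(2R)-2-[11-(tert-butyldimethylsilyloxy)undecyl]-6-oxooxan-4-yl}-3-oxobutanoate (Michael adduct, not isolated, drawn neutral, other centres undefined) | COC(=O)C(C(C)=O)C1CC(=O)O[C@H](CCCCCCCCCCCO[Si](C)(C)C(C)(C)C)C1 | intermediate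
15 | methyl 2-[(2R)-13-(tert-butyldimethylsilyloxy)-2-hydroxytridecyl]-4,6-dioxocyclohexane-1-carboxylate (ring A closed, not isolated, drawn neutral, ring centres undefined) | COC(=O)C1C(C[C@H](O)CCCCCCCCCCCO[Si](C)(C)C(C)(C)C)CC(=O)CC1=O | intermediate
16 | (3R)-3-[11-(tert-butyldimethylsilyloxy)undecyl]-3,4,4a,5,7,8a-hexahydroisochromene-1,6,8-trione (enolised, mixture at C4a and C8a) | O=C1O[C@H](CCCCCCCCCCCO[Si](C)(C)C(C)(C)C)CC2CC(=O)CC(=O)C12 | intermediate
17 | (3R)-3-[11-(tert-butyldimethylsilyloxy)undecyl]-6,8-dihydroxy-3,4-dihydroisochromen-1-one | Oc1cc(O)c2c(c1)C[C@@H](CCCCCCCCCCCO[Si](C)(C)C(C)(C)C)OC2=O | intermediate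
18 | (3R)-3-[11-(tert-butyldimethylsilyloxy)undecyl]-8-hydroxy-6-methoxy-3,4-dihydroisochromen-1-one | COc1cc(O)c2c(c1)C[C@@H](CCCCCCCCCCCO[Si](C)(C)C(C)(C)C)OC2=O | intermediate
19 | (3R)-8-hydroxy-3-(11-hydroxyundecyl)-6-methoxy-3,4-dihydroisochromen-1-one (CNP0140068.1) | COc1cc(O)c2c(c1)C[C@@H](CCCCCCCCCCCO)OC2=O | target

**Total step count:** 10. **Longest linear sequence:** 10 steps (1 → 19).

**Steps most likely to fail**

Step 7 (key step, no precedent for this acceptor class).
- What may go wrong:
  - eliminative opening of the unsaturated lactone after γ-deprotonation, which would also destroy the stereocentre;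
  - reversal of the conjugate addition on heating;
  - stalling after the Michael stage because too little methyl-ketone enolate is present.
- Fallback: it uses known chemistry and buys ring A as an arene instead of building it. It sets out from epoxide 6 and comes back to the route at target 19.
- N,N-Diethyl-2,4-dimethoxybenzamide F1 (purchased) is deprotonated next to the amide by directed ortho metalation (s-BuLi, TMEDA, THF, −78 °C) to 2-(diethylcarbamoyl)-3,5-dimethoxyphenyllithium F2.
- F2 opens 6 at its CH2 terminus (BF3·OEt2, −78 °C) to N,N-diethyl-2-[(2R)-13-(tert-butyldimethylsilyloxy)-2-hydroxytridecyl]-4,6-dimethoxybenzamide F3.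
- TsOH·H2O in refluxing toluene lactonises this with loss of the amine and of the silyl group to (3R)-3-(11-hydroxyundecyl)-6,8-dimethoxy-3,4-dihydroisochromen-1-one F4.
- BCl3 (CH2Cl2, −78 → 0 °C) then cleaves only the C8 methyl ether, which chelates to the C1 carbonyl, and gives 19.

Step 8.
- What may go wrong:
  - slow hydride transfer from an electron-poor enolised tricarbonyl;
  - addition of the enol to the quinone;
  - over-oxidation of the resorcinol;
  - partial loss of the silyl group caused by the acidic hydroquinone.
- Fallback: it methylates first and then introduces the missing unsaturation site-specifically by syn elimination. It sets out from 16 and comes back at 18, so step 9 is no longer needed.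
- The vinylogous acid is O-methylated (TMSCHN2, toluene–MeOH, 0 °C). This should go mainly to the less hindered C6 oxygen and give (3R)-3-[11-(tert-butyldimethylsilyloxy)undecyl]-6-methoxy-3,4,4a,5-tetrahydroisochromene-1,8(8aH)-dione F5.
- The remaining doubly activated C8a–H is selenenylated (PhSeCl, pyridine, CH2Cl2, 0 °C) to the 8a-(phenylselanyl) derivative F6.
- H2O2 oxidises this to the 8a-(phenylseleninyl) derivative F7, whose syn elimination across C8a–C4a gives a cross-conjugated dienone that tautomerises to 18.

Step 2.
- What may go wrong: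
  - homocoupling during Grignard formation from the primary bromide;
  - opening of the epoxide by magnesium halide;
  - competing substitution at C–Cl.
- Fallback: it replaces the Grignard reagent by an acetylide. It sets out from (R)-epichlorohydrin 3 and comes back at 5.
- Dec-9-yn-1-ol F8 (purchased) is silylated (TBSCl, imidazole, CH2Cl2) to tert-butyl(dec-9-yn-1-yloxy)dimethylsilane F9.
- F9 is deprotonated (n-BuLi, THF, −78 °C) to the lithium acetylide F10.
- F10 opens 3 at the ring CH2 under BF3·OEt2 promotion to (2R)-13-(tert-butyldimethylsilyloxy)-1-chlorotridec-4-yn-2-ol F11.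
- Hydrogenation (H2, Pd/C, EtOAc) saturates the triple bond and gives 5 with the same (R) carbinol.

**Further compounds**
F1 | step 7 | N,N-diethyl-2,4-dimethoxybenzamide (purchased) | CCN(CC)C(=O)c1ccc(OC)cc1OC
F2 | step 7 | 2-(diethylcarbamoyl)-3,5-dimethoxyphenyllithium | [Li]c1cc(OC)cc(OC)c1C(=O)N(CC)CC
F3 | step 7 | N,N-diethyl-2-[(2R)-13-(tert-butyldimethylsilyloxy)-2-hydroxytridecyl]-4,6-dimethoxybenzamide | CCN(CC)C(=O)c1c(OC)cc(OC)cc1C[C@H](O)CCCCCCCCCCCO[Si](C)(C)C(C)(C)C
F4 | step 7 | (3R)-3-(11-hydroxyundecyl)-6,8-dimethoxy-3,4-dihydroisochromen-1-one | COc1cc(OC)c2c(c1)C[C@@H](CCCCCCCCCCCO)OC2=O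
F5 | step 8 | (3R)-3-[11-(tert-butyldimethylsilyloxy)undecyl]-6-methoxy-3,4,4a,5-tetrahydroisochromene-1,8(8aH)-dione | COC1=CC(=O)C2C(C1)C[C@@H](CCCCCCCCCCCO[Si](C)(C)C(C)(C)C)OC2=O
F6 | step 8 | 8a-(phenylselanyl) derivative of F5 | COC1=CC(=O)C2([Se]c3ccccc3)C(C1)C[C@@H](CCCCCCCCCCCO[Si](C)(C)C(C)(C)C)OC2=O
F7 | step 8 | 8a-(phenylseleninyl) derivative of F5 | COC1=CC(=O)C2([Se](=O)c3ccccc3)C(C1)C[C@@H](CCCCCCCCCCCO[Si](C)(C)C(C)(C)C)OC2=O
F8 | step 2 | dec-9-yn-1-ol (purchased) | C#CCCCCCCCCO
F9 | step 2 | tert-butyl(dec-9-yn-1-yloxy)dimethylsilane | C#CCCCCCCCCO[Si](C)(C)C(C)(C)C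
F10 | step 2 | lithium acetylide of F9 | [Li]C#CCCCCCCCCO[Si](C)(C)C(C)(C)C
F11 | step 2 | (2R)-13-(tert-butyldimethylsilyloxy)-1-chlorotridec-4-yn-2-ol | ClC[C@H](O)CC#CCCCCCCCCO[Si](C)(C)C(C)(C)C
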